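**Strategy.** Everything rests on cutting the three aryl C–O bonds of the acylphloroglucinol ring in one stroke. The hydroxylated ring carbons C2, C4 and C6 stand ortho, para and ortho to the acyl-bearing carbon C1, the very positions from which a ketone carbonyl can take up the negative charge of an addition–elimination. A 2,4,6-trifluorophenyl ketone that already carries the full 10-phenyldecyl chain is therefore treated with excess sodium benzyloxide, which should exchange every fluoride for a benzyl ether in a single operation. This precursor arises from lithiated 1,3,5-trifluorobenzene and the Weinreb amide of 11-phenylundecanoic acid; hydrogenolysis of the three benzyl ethers then uncovers the target.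

Key step: step 3

Remark: 11-phenylundecanoic acid is taken as a purchasable ω-phenyl fatty acid, and the para fluoride is assumed to leave first; ortho-first isomers would converge on the same tris-ether.

**Step 1**
Reactants: 1 11-phenylundecanoic acid; 2 N,O-dimethylhydroxylamine hydrochloride
Product: 4 N-methoxy-N-methyl-11-phenylundecanamide, via acyl imidazolide 3 (not isolated)
Conditions: CDI (1.1 equiv), CH2Cl2, rt; then 2 (1.2 equiv), rt
Reagents that add atoms: N,O-dimethylhydroxylamine hydrochloride (compound 2), CNOC.Cl
Why: CDI should turn the acid into acyl imidazolide 3 with loss of CO2, and the amine salt then protonates the imidazolide and acylates at nitrogen, a standard Weinreb amide coupling in which the alkyl chain and phenyl ring are inert.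

**Step 2**
Reactants: 4 N-methoxy-N-methyl-11-phenylundecanamide; 5 1,3,5-trifluorobenzene
Product: 8 1-(2,4,6-trifluorophenyl)-11-phenylundecan-1-one, via 2,4,6-trifluorophenyllithium 6 (not isolated), via lithium hemiaminal adduct 7 (not isolated)
Conditions: 5 (1.3 equiv), n-BuLi (1.25 equiv), THF, −78 °C; then 4, −78 → −60 °C; 1 M HCl quench at −60 °C
Reagents that add atoms: none
Why: The C–H flanked by two fluorines of 5 should be deprotonated cleanly at −78 °C (ortho-lithiation), and aryllithium 6 adds once to the amide to give the chelated tetrahedral adduct 7, which releases the ketone only on acidic quench (Weinreb ketone synthesis), while the low temperature keeps 6 from losing LiF to an aryne.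

**Step 3**
Reactants: 8 1-(2,4,6-trifluorophenyl)-11-phenylundecan-1-one; 9 benzyl alcohol
Product: 13 1-[2,4,6-tris(benzyloxy)phenyl]-11-phenylundecan-1-one, via sodium benzyloxide 10 (not isolated), via 4-benzyloxy-2,6-difluorophenyl ketone 11 (not isolated), via 2,4-bis(benzyloxy)-6-fluorophenyl ketone 12 (not isolated)
Conditions: NaH (5 equiv), BnOH (solvent), 0 °C → rt; then 8, rt → 90 °C, Ar
Reagents that add atoms: benzyl alcohol (compound 9, used as its sodium salt 10), OCc1ccccc1
Why: Benzyloxide adds to a fluorine-bearing ring carbon to form a Meisenheimer anion whose charge resides on C1, C3 and C5 and is drained from C1 into the ketone carbonyl, after which fluoride departs; this addition–elimination runs three times, at C4, C2 and C6, through 11 and 12. The closest known reaction type is alkoxide SNAr on fluoroarenes bearing an ortho or para acyl group, here driven to exhaustive substitution. No ring is closed and no stereocentre is created. Because C2, C4 and C6 are mutually meta, an ether already installed never sits on a charge-bearing carbon of the next Meisenheimer anion, so the later displacements are retarded only through the weakened and twisted carbonyl acceptor and should yield to heat and excess alkoxide. The selectivity needed is attack at the three C–F carbons in preference to addition to, hydride transfer to or enolisation of the ketone. It is secured by the two ortho substituents that screen the carbonyl (any hemiketal formed reverts), by the benzyl alcohol medium, which reprotonates the enolate so that only a small fraction of the ketone is ever parked as the unreactive enolate, and by working under argon so that no benzaldehyde accumulates.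

**Step 4**
Reactants: 13 1-[2,4,6-tris(benzyloxy)phenyl]-11-phenylundecan-1-one
Product: 14 1-(2,4,6-trihydroxyphenyl)-11-phenylundecan-1-one
Conditions: H2 (1 atm), 10% Pd/C, EtOAc/MeOH, rt
Reagents that add atoms: none
Why: Catalytic hydrogenolysis should cleave the three benzylic C–O bonds to toluene, while the ketone (deactivated by three oxygen donors and hydrogen-bonded to the ortho hydroxyls once they are freed) and the terminal phenyl ring are not reduced at one atmosphere.

**Compound list**
1 | 11-phenylundecanoic acid | O=C(O)CCCCCCCCCCc1ccccc1 | starting material
2 | N,O-dimethylhydroxylamine hydrochloride | CNOC.Cl | starting material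
3 | 1-(1H-imidazol-1-yl)-11-phenylundecan-1-one (acyl imidazolide) | O=C(CCCCCCCCCCc1ccccc1)n1ccnc1 | intermediate (not isolated)
4 | N-methoxy-N-methyl-11-phenylundecanamide | CON(C)C(=O)CCCCCCCCCCc1ccccc1 | intermediate
5 | 1,3,5-trifluorobenzene | Fc1cc(F)cc(F)c1 | starting material
6 | 2,4,6-trifluorophenyllithium | [Li]c1c(F)cc(F)cc1F | intermediate (not isolated)
7 | lithium 1-[methoxy(methyl)amino]-11-phenyl-1-(2,4,6-trifluorophenyl)undecan-1-olate (racemic tetrahedral adduct) | [Li]OC(CCCCCCCCCCc1ccccc1)(N(C)OC)c1c(F)cc(F)cc1F | intermediate (not isolated)
8 | 1-(2,4,6-trifluorophenyl)-11-phenylundecan-1-one | O=C(CCCCCCCCCCc1ccccc1)c1c(F)cc(F)cc1F | intermediate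
9 | benzyl alcohol | OCc1ccccc1 | starting material
10 | sodium benzyloxide | [Na+].[O-]Cc1ccccc1 | intermediate (not isolated)
11 | 1-[4-(benzyloxy)-2,6-difluorophenyl]-11-phenylundecan-1-one | O=C(CCCCCCCCCCc1ccccc1)c1c(F)cc(OCc2ccccc2)cc1F | intermediate (not isolated)
12 | 1-[2,4-bis(benzyloxy)-6-fluorophenyl]-11-phenylundecan-1-one | O=C(CCCCCCCCCCc1ccccc1)c1c(F)cc(OCc2ccccc2)cc1OCc1ccccc1 | intermediate (not isolated)
13 | 1-[2,4,6-tris(benzyloxy)phenyl]-11-phenylundecan-1-one | O=C(CCCCCCCCCCc1ccccc1)c1c(OCc2ccccc2)cc(OCc2ccccc2)cc1OCc1ccccc1 | intermediate
14 | 1-(2,4,6-trihydroxyphenyl)-11-phenylundecan-1-one | O=C(CCCCCCCCCCc1ccccc1)c1c(O)cc(O)cc1O | target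

**Total step count:** 4
**Longest linear sequence:** 4 steps (1 → 4 → 8 → 13 → 14)

**Steps most likely to fail**

Step 3. The third displacement may stall at the monofluoride stage once two donor ethers have weakened and twisted the carbonyl acceptor. The hot alkoxide may also transfer hydride to the ketone and start aldol chemistry at the α-methylene. The fallback sets out from 1 and rejoins the route at 14. Acid 1 is converted with oxalyl chloride and catalytic DMF in CH2Cl2 into 11-phenylundecanoyl chloride F1. F1 then C-acylates an excess of purchased phloroglucinol (benzene-1,3,5-triol) under AlCl3 in CH2Cl2/MeNO2 (Friedel–Crafts acylation) to give 14 directly. The alkylbenzene terminus is far less nucleophilic than the triol and should not compete.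

Step 2. Addition of the doubly ortho-fluorinated aryllithium to the amide may be slow at the temperatures at which it survives, so that LiF loss to an aryne or deprotonation of the amide α-methylene takes over. The fallback sets out from 4 and rejoins the route at 8. Amide 4 is reduced with i-Bu2AlH in THF at −78 °C to 11-phenylundecanal F2. This far more electrophilic aldehyde is treated at −78 °C with 6, generated as in step 2, to give racemic 11-phenyl-1-(2,4,6-trifluorophenyl)undecan-1-ol F3. Dess–Martin oxidation in CH2Cl2 then returns ketone 8.

Step 4. The aryl ketone may be over-reduced to the carbinol or the methylene, or the two hindered ortho ethers may cleave sluggishly. The fallback sets out from 13 and rejoins the route at 14. Non-reductive debenzylation with BCl3 and pentamethylbenzene as benzyl-cation scavenger in CH2Cl2 at −78 °C should give 14 directly. This fallback makes no new compound (F0).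

**Further compounds**
F1 | step 3 | 11-phenylundecanoyl chloride | O=C(Cl)CCCCCCCCCCc1ccccc1
F2 | step 2 | 11-phenylundecanal | O=CCCCCCCCCCCc1ccccc1
F3 | step 2 | 11-phenyl-1-(2,4,6-trifluorophenyl)undecan-1-ol (racemic) | OC(CCCCCCCCCCc1ccccc1)c1c(F)cc(F)cc1F
F0 | step 4 | none | none
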